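**Strategy.** Ring B of the target is a C6-oxygenated cyclohexane whose C5–C10 edge is shared with ring A, with isopropyl at C7 next to C6. The route disconnects ring B at C6–C7 and C8–C9: a ring A-fused cyclobutanone (C6, C5, C10, C9; C4 carbinol and C10 methyl already set) takes up the two carbons of a silyl isopropyl alkyne as C7–C8. One nickel-catalysed operation cleaves C6–C9 and closes ring B as a 6-oxo-7-ene with all skeletal carbons in place. The precursor is a cis-bicyclo[4.2.0]octan-7-one carrying the C10 methyl at one bridgehead and a silyl-protected tertiary carbinol at C4; C5 is inverted later through its enolate.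

Key step: step 6

Remark: ring atoms carry eudesmane numbers (C4 carbinol carbon, C5 and C10 ring-fusion carbons, C6 carbon bearing the ester oxygen, C7 carbon bearing isopropyl), β is the face of the C10 methyl, and the target is read as 4β-OH, 5α-H, 6β-acyloxy, 7β-isopropyl, 10β-methyl, that is (4S,5S,6R,7S,10R).

**Step 1**
Reactants: 1 3-methylcyclohex-2-en-1-one
Product: 2 (1S)-1,3-dimethylcyclohex-2-en-1-ol
Conditions: Me2Zn, Ti(Oi-Pr)4, trans-1,2-bis(hydroxycamphorsulfonamido)cyclohexane (cat., enantiomer that gives the S carbinol), toluene/hexane, rt; then H2O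
Reagents that add atoms: dimethylzinc, C[Zn]C
Why: Titanium-promoted catalytic asymmetric 1,2-addition of a dialkylzinc to a cyclic enone: the chiral bis(sulfonamide) titanium complex activates the carbonyl and delivers methyl to one face, which sets C4 as S, and the non-acidic quench and work-up keep the tertiary allylic alcohol from ionising to its symmetric allyl cation, the route by which it would racemise.

**Step 2**
Reactants: 2 (1S)-1,3-dimethylcyclohex-2-en-1-ol
Product: 3 tert-butyl{[(1S)-1,3-dimethylcyclohex-2-en-1-yl]oxy}dimethylsilane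
Conditions: t-BuMe2SiOTf, 2,6-lutidine, CH2Cl2, −78 to 0 °C
Reagents that add atoms: tert-butyldimethylsilyl trifluoromethanesulfonate, CC(C)(C)[Si](C)(C)OS(=O)(=O)C(F)(F)F
Why: Silylation of a tertiary alcohol with a silyl triflate and a hindered pyridine base stays non-acidic and leaves C4 untouched, and the tert-butyldimethylsilyl group is chosen because a tertiary ether of this kind should outlast ZnCl2, the nickel step, fluoride at room temperature in step 7 and the amide base in step 8.

**Step 3**
Reactants: 3 tert-butyl{[(1S)-1,3-dimethylcyclohex-2-en-1-yl]oxy}dimethylsilane; 4 trichloroacetyl chloride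
Product: 6 (1S,5S,6S)-5-[(tert-butyldimethylsilyl)oxy]-8,8-dichloro-1,5-dimethylbicyclo[4.2.0]octan-7-one, via dichloroketene 5 (not isolated)
Conditions: Zn–Cu couple, Et2O/DME, rt, slow addition of 4
Reagents that add atoms: none
Why: Ketene–alkene [2+2] cycloaddition with dichloroketene made in the flask by zinc dechlorination of 4: the ketene carbonyl carbon bonds to the less substituted alkene carbon (C5) and the CCl2 carbon to C10, the cis fusion is inherent, and approach anti to the bulky silyloxy group, which should sit pseudoaxial at C4, places the four-membered ring on the α face and so sets C10 and the provisional C5 relative to C4, while DME ties up ZnCl2 so that the tertiary allylic ether does not ionise.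

**Step 4**
Reactants: 6 (1S,5S,6S)-5-[(tert-butyldimethylsilyl)oxy]-8,8-dichloro-1,5-dimethylbicyclo[4.2.0]octan-7-one
Product: 7 (1R,5S,6S)-5-[(tert-butyldimethylsilyl)oxy]-1,5-dimethylbicyclo[4.2.0]octan-7-one
Conditions: Zn, NH4Cl, MeOH, rt
Reagents that add atoms: none
Why: Zinc reduction of an α,α-dichlorocyclobutanone through its zinc enolate with NH4Cl as a mild proton source removes both chlorines without opening the strained ketone, cleaving the silyl ether or touching a stereocentre.

**Step 5**
Reactants: 8 3-methylbut-1-yne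
Product: 10 trimethyl(3-methylbut-1-yn-1-yl)silane, via lithium acetylide 9 (not isolated)
Conditions: n-BuLi, THF, −78 °C; Me3SiCl, −78 °C to rt
Reagents that add atoms: chlorotrimethylsilane, C[Si](C)(C)Cl
Why: Deprotonation of the terminal alkyne and C-silylation of the lithium acetylide 9 is a standard alkyne protection, and the Me3Si group both suppresses alkyne oligomerisation at nickel and directs the orientation of insertion in step 6.

**Step 6**
Reactants: 7 (1R,5S,6S)-5-[(tert-butyldimethylsilyl)oxy]-1,5-dimethylbicyclo[4.2.0]octan-7-one; 10 trimethyl(3-methylbut-1-yn-1-yl)silane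
Product: 13 (4aR,8S,8aS)-8-[(tert-butyldimethylsilyl)oxy]-4a,8-dimethyl-2-(propan-2-yl)-3-(trimethylsilyl)-4a,5,6,7,8,8a-hexahydronaphthalen-1(4H)-one, via oxanickelacyclopentene 11 (not isolated), via nickelacycloheptenone 12 (not isolated)
Conditions: Ni(cod)2 (10 mol%), PCy3 (20 mol%), toluene, 100 °C, 10 in excess
Reagents that add atoms: none
Why: Proposed new method: zerovalent nickel carrying PCy3 should couple the C6 carbonyl of 7 with the alkyne by oxidative cyclisation to the spiro oxanickelacyclopentene 11, the C6–C7 bond forming at the isopropyl-bearing alkyne carbon so that the silyl-bearing carbon C8 is the one bound to nickel. β-Carbon elimination, driven by release of cyclobutane strain, should then break C6–C9 and give the seven-membered nickelacycle 12, from which C–C reductive elimination forms C8–C9 and frees zerovalent nickel. The closest known reaction type is the nickel-catalysed intermolecular [4+2] ring expansion of simple monocyclic cyclobutanones with internal alkynes to cyclohex-2-enones, whereas a ring-fused cyclobutanone next to a fully substituted carbon and a silyl isopropyl alkyne go beyond it. Ring B is closed by that reductive elimination, which amounts to insertion of C7–C8 into the C6–C9 bond. No stereocentre is formed, C4 and C10 are spectators and C5 keeps its bond to C6 and stays cis to the C10 methyl. The step needs cleavage of C6–C9 in preference to C6–C5, which the primary, less hindered C9 against a methine flanked by two quaternary carbons should secure, and it needs isopropyl next to the carbonyl, which the preference of nickel for the silyl-substituted carbon in the oxidative cyclisation should secure.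

**Step 7**
Reactants: 13 (4aR,8S,8aS)-8-[(tert-butyldimethylsilyl)oxy]-4a,8-dimethyl-2-(propan-2-yl)-3-(trimethylsilyl)-4a,5,6,7,8,8a-hexahydronaphthalen-1(4H)-one
Product: 14 (4aR,8S,8aS)-8-[(tert-butyldimethylsilyl)oxy]-4a,8-dimethyl-2-(propan-2-yl)-4a,5,6,7,8,8a-hexahydronaphthalen-1(4H)-one
Conditions: Bu4NF·3H2O, CuI (20 mol%), THF, rt
Reagents that add atoms: none
Why: Fluoride-promoted protodesilylation of an alkenylsilane, assisted by CuI and helped by the conjugated C6 carbonyl, replaces Me3Si at C8 by hydrogen while the hindered tertiary tert-butyldimethylsilyl ether resists Bu4NF at room temperature, and any base-induced change at C5 is harmless because step 8 passes through the C5 enolate.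

**Step 8**
Reactants: 14 (4aR,8S,8aS)-8-[(tert-butyldimethylsilyl)oxy]-4a,8-dimethyl-2-(propan-2-yl)-4a,5,6,7,8,8a-hexahydronaphthalen-1(4H)-one
Product: 16 (4aR,8S,8aR)-8-[(tert-butyldimethylsilyl)oxy]-4a,8-dimethyl-2-(propan-2-yl)-4a,5,6,7,8,8a-hexahydronaphthalen-1(4H)-one, via lithium dienolate 15 (not isolated)
Conditions: LiN(i-Pr)2, THF, −78 °C; then AcOH, −78 °C
Reagents that add atoms: none
Why: Kinetic α′ deprotonation of the enone, whose only α hydrogen is at C5, gives the cross-conjugated lithium dienolate 15, and irreversible protonation at −78 °C should come from the α face, away from the angular C10 methyl that stands perpendicular to the enolate plane and from the C4 silyloxy group on the same β side, which sets C5 as 5α-H (trans fusion) by kinetic enolate protonation without relying on an equilibrium, and the cold lithium enolate should not expel the β-silyloxy group.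

**Step 9**
Reactants: 16 (4aR,8S,8aR)-8-[(tert-butyldimethylsilyl)oxy]-4a,8-dimethyl-2-(propan-2-yl)-4a,5,6,7,8,8a-hexahydronaphthalen-1(4H)-one
Product: 17 (2S,4aR,8S,8aR)-8-[(tert-butyldimethylsilyl)oxy]-4a,8-dimethyl-2-(propan-2-yl)octahydronaphthalen-1(2H)-one
Conditions: H2 (1 atm), Pd/C, EtOAc, rt
Reagents that add atoms: none
Why: Heterogeneous catalytic hydrogenation of the trisubstituted C7=C8 bond of the enone delivers both hydrogens to the α face, opposite the axial C10 methyl, so that isopropyl becomes β and equatorial (C7 S), and the neutral conditions cannot epimerise C5.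

**Step 10**
Reactants: 17 (2S,4aR,8S,8aR)-8-[(tert-butyldimethylsilyl)oxy]-4a,8-dimethyl-2-(propan-2-yl)octahydronaphthalen-1(2H)-one
Product: 18 (1R,2S,4aR,8S,8aS)-8-[(tert-butyldimethylsilyl)oxy]-4a,8-dimethyl-2-(propan-2-yl)decahydronaphthalen-1-ol
Conditions: LiAlH4, THF, 0 °C; then H2O
Reagents that add atoms: none
Why: Hydride reduction of a cyclohexanone whose β face at C6 is screened by the axial C10 methyl and the axial C4 silyloxy group, so that even the small AlH4− attacks from the α (equatorial) side and gives the axial 6β alcohol (C6 R), as in the reduction of 6-oxo steroids.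

**Step 11**
Reactants: 18 (1R,2S,4aR,8S,8aS)-8-[(tert-butyldimethylsilyl)oxy]-4a,8-dimethyl-2-(propan-2-yl)decahydronaphthalen-1-ol
Product: 19 (1S,4aR,7S,8R,8aS)-1,4a-dimethyl-7-(propan-2-yl)decahydronaphthalene-1,8-diol
Conditions: 48% aqueous HF, MeCN, 0 °C to rt
Reagents that add atoms: none
Why: Acidic fluoride cleavage of a silyl ether, for which the small reagent HF reaches even this tertiary, flanked silicon–oxygen bond, frees the 4β-hydroxyl to give the 4β,6β-diol without touching a stereocentre.

**Step 12**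
Reactants: 20 (2E)-3-(3-hydroxyphenyl)prop-2-enoic acid
Product: 22 (2E)-3-{3-[(tert-butyldimethylsilyl)oxy]phenyl}prop-2-enoic acid, via bis-silylated acid 21 (not isolated)
Conditions: t-BuMe2SiCl, imidazole, DMF, rt; then AcOH/THF/H2O, rt
Reagents that add atoms: tert-butyldimethylsilyl chloride, CC(C)(C)[Si](C)(C)Cl
Why: Silylation of both acidic groups followed by hydrolysis of the far more labile silyl ester in the same flask leaves the aryl silyl ether, the usual way to mask the phenol of a hydroxycinnamic acid, and the E double bond is not affected.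

**Step 13**
Reactants: 19 (1S,4aR,7S,8R,8aS)-1,4a-dimethyl-7-(propan-2-yl)decahydronaphthalene-1,8-diol; 22 (2E)-3-{3-[(tert-butyldimethylsilyl)oxy]phenyl}prop-2-enoic acid
Product: 24 (1R,2S,4aR,8S,8aS)-8-hydroxy-4a,8-dimethyl-2-(propan-2-yl)decahydronaphthalen-1-yl (2E)-3-{3-[(tert-butyldimethylsilyl)oxy]phenyl}prop-2-enoate, via mixed anhydride 23 (not isolated)
Conditions: 22, 2,4,6-Cl3C6H2COCl, Et3N, THF, rt; then 19, DMAP, toluene, 80 °C
Reagents that add atoms: none
Why: Yamaguchi esterification: DMAP attacks the mixed anhydride 23 at the unhindered cinnamoyl carbonyl and the acylpyridinium acylates the secondary 6β-hydroxyl, with heat to offset its axial, flanked position, while the tertiary 4β-hydroxyl is too hindered to react and C6 keeps its configuration because its C–O bond is not broken.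

**Step 14**
Reactants: 24 (1R,2S,4aR,8S,8aS)-8-hydroxy-4a,8-dimethyl-2-(propan-2-yl)decahydronaphthalen-1-yl (2E)-3-{3-[(tert-butyldimethylsilyl)oxy]phenyl}prop-2-enoate
Product: 25 (1R,2S,4aR,8S,8aS)-8-hydroxy-4a,8-dimethyl-2-(propan-2-yl)decahydronaphthalen-1-yl (2E)-3-(3-hydroxyphenyl)prop-2-enoate
Conditions: Bu4NF, AcOH, THF, 0 °C
Reagents that add atoms: none
Why: Fluoride cleavage of an aryl silyl ether is fast at 0 °C, and buffering with AcOH keeps the medium from becoming basic enough to cleave or shift the cinnamate ester, which gives the target with all five stereocentres and the E alkene intact.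

**Compound list**

1 | 3-methylcyclohex-2-en-1-one | CC1=CC(=O)CCC1 | starting material
2 | (1S)-1,3-dimethylcyclohex-2-en-1-ol | CC1=C[C@@](C)(O)CCC1 | intermediate
3 | tert-butyl{[(1S)-1,3-dimethylcyclohex-2-en-1-yl]oxy}dimethylsilane | CC1=C[C@@](C)(O[Si](C)(C)C(C)(C)C)CCC1 | intermediate
4 | trichloroacetyl chloride | ClC(=O)C(Cl)(Cl)Cl | starting material
5 | dichloroketene | O=C=C(Cl)Cl | intermediate
6 | (1S,5S,6S)-5-[(tert-butyldimethylsilyl)oxy]-8,8-dichloro-1,5-dimethylbicyclo[4.2.0]octan-7-one | O=C1C(Cl)(Cl)[C@@]2(C)CCC[C@](C)(O[Si](C)(C)C(C)(C)C)[C@H]21 | intermediate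
7 | (1R,5S,6S)-5-[(tert-butyldimethylsilyl)oxy]-1,5-dimethylbicyclo[4.2.0]octan-7-one (ring A-fused cyclobutanone, C6=O on C5, C9H2 on C10) | O=C1C[C@@]2(C)CCC[C@](C)(O[Si](C)(C)C(C)(C)C)[C@H]21 | intermediate
8 | 3-methylbut-1-yne | CC(C)C#C | starting material
9 | lithium 3-methylbut-1-yn-1-ide | [Li]C#CC(C)C | intermediate
10 | trimethyl(3-methylbut-1-yn-1-yl)silane | CC(C)C#C[Si](C)(C)C | intermediate
11 | spiro oxanickelacyclopentene (ring Ni–O–C6–C7=C8, PCy3 on nickel, cyclobutane intact) | CC(C)C1=C([Si](C)(C)C)[Ni](P(C4CCCCC4)(C4CCCCC4)C4CCCCC4)OC12C[C@@]3(C)CCC[C@](C)(O[Si](C)(C)C(C)(C)C)[C@H]32 | intermediate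
12 | seven-membered nickelacycle (ring Ni–C9–C10–C5–C6(=O)–C7=C8, PCy3 on nickel) | CC(C)C1=C([Si](C)(C)C)[Ni](P(C4CCCCC4)(C4CCCCC4)C4CCCCC4)C[C@@]3(C)CCC[C@](C)(O[Si](C)(C)C(C)(C)C)[C@H]3C1=O | intermediate
13 | (4aR,8S,8aS)-8-[(tert-butyldimethylsilyl)oxy]-4a,8-dimethyl-2-(propan-2-yl)-3-(trimethylsilyl)-4a,5,6,7,8,8a-hexahydronaphthalen-1(4H)-one (cis-fused 8-silyl eudesm-7-en-6-one) | CC(C)C1=C([Si](C)(C)C)C[C@@]2(C)CCC[C@](C)(O[Si](C)(C)C(C)(C)C)[C@H]2C1=O | intermediate
14 | (4aR,8S,8aS)-8-[(tert-butyldimethylsilyl)oxy]-4a,8-dimethyl-2-(propan-2-yl)-4a,5,6,7,8,8a-hexahydronaphthalen-1(4H)-one (cis-fused, 5β-H) | CC(C)C1=CC[C@@]2(C)CCC[C@](C)(O[Si](C)(C)C(C)(C)C)[C@H]2C1=O | intermediate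
15 | lithium dienolate of 14 (C5=C6–OLi, C7=C8; C4 S, C10 R) | CC(C)C1=CC[C@@]2(C)CCC[C@](C)(O[Si](C)(C)C(C)(C)C)C2=C1O[Li] | intermediate
16 | (4aR,8S,8aR)-8-[(tert-butyldimethylsilyl)oxy]-4a,8-dimethyl-2-(propan-2-yl)-4a,5,6,7,8,8a-hexahydronaphthalen-1(4H)-one (trans-fused, 5α-H) | CC(C)C1=CC[C@@]2(C)CCC[C@](C)(O[Si](C)(C)C(C)(C)C)[C@@H]2C1=O | intermediate
17 | (2S,4aR,8S,8aR)-8-[(tert-butyldimethylsilyl)oxy]-4a,8-dimethyl-2-(propan-2-yl)octahydronaphthalen-1(2H)-one | CC(C)[C@@H]1CC[C@@]2(C)CCC[C@](C)(O[Si](C)(C)C(C)(C)C)[C@@H]2C1=O | intermediate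
18 | (1R,2S,4aR,8S,8aS)-8-[(tert-butyldimethylsilyl)oxy]-4a,8-dimethyl-2-(propan-2-yl)decahydronaphthalen-1-ol | CC(C)[C@@H]1CC[C@@]2(C)CCC[C@](C)(O[Si](C)(C)C(C)(C)C)[C@@H]2[C@@H]1O | intermediate
19 | (1S,4aR,7S,8R,8aS)-1,4a-dimethyl-7-(propan-2-yl)decahydronaphthalene-1,8-diol (eudesmane-4β,6β-diol) | CC(C)[C@@H]1CC[C@@]2(C)CCC[C@](C)(O)[C@@H]2[C@@H]1O | intermediate
20 | (2E)-3-(3-hydroxyphenyl)prop-2-enoic acid | OC(=O)/C=C/c1cccc(O)c1 | starting material
21 | tert-butyldimethylsilyl (2E)-3-{3-[(tert-butyldimethylsilyl)oxy]phenyl}prop-2-enoate | CC(C)(C)[Si](C)(C)OC(=O)/C=C/c1cccc(O[Si](C)(C)C(C)(C)C)c1 | intermediate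
22 | (2E)-3-{3-[(tert-butyldimethylsilyl)oxy]phenyl}prop-2-enoic acid | OC(=O)/C=C/c1cccc(O[Si](C)(C)C(C)(C)C)c1 | intermediate
23 | (2E)-3-{3-[(tert-butyldimethylsilyl)oxy]phenyl}prop-2-enoic 2,4,6-trichlorobenzoic anhydride | O=C(OC(=O)c1c(Cl)cc(Cl)cc1Cl)/C=C/c1cccc(O[Si](C)(C)C(C)(C)C)c1 | intermediate
24 | (1R,2S,4aR,8S,8aS)-8-hydroxy-4a,8-dimethyl-2-(propan-2-yl)decahydronaphthalen-1-yl (2E)-3-{3-[(tert-butyldimethylsilyl)oxy]phenyl}prop-2-enoate | CC(C)[C@@H]1CC[C@@]2(C)CCC[C@](C)(O)[C@@H]2[C@@H]1OC(=O)/C=C/c1cccc(O[Si](C)(C)C(C)(C)C)c1 | intermediate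
25 | (1R,2S,4aR,8S,8aS)-8-hydroxy-4a,8-dimethyl-2-(propan-2-yl)decahydronaphthalen-1-yl (2E)-3-(3-hydroxyphenyl)prop-2-enoate | CC(C)[C@@H]1CC[C@@]2(C)CCC[C@](C)(O)[C@@H]2[C@@H]1OC(=O)/C=C/c1cccc(O)c1 | target

**Step count**

Total steps: 14. Longest linear sequence: 12 (steps 1–4, 6–11, 13 and 14, from 1).

**Steps most likely to fail**

1. Step 6 (the step beyond known chemistry). The hindered fused ketone may fail to undergo oxidative cyclisation, nickel may insert into C6–C5 in place of C6–C9, the alkyne may enter with reversed orientation, or the alkyne may oligomerise. The fallback uses known chemistry only, sets out from 7 and comes back at 14. Kinetic enolisation toward C9 with silylation (LiN(i-Pr)2, Me3SiCl, THF, −78 °C) gives the cyclobutene silyl enol ether F1. Ozonolysis (O3, CH2Cl2/MeOH, −78 °C, then Me2S) cleaves C6=C9 to the cis aldehyde acid F2. Wittig methoxymethylenation (Ph3P=CHOMe in excess, THF) adds C8 and gives the enol ether acid F3. Isobutyllithium (2 equivalents, Et2O, 0 °C) turns the carboxylate into the isobutyl ketone F4, which brings in C7 with its isopropyl group. Dilute HCl in THF hydrolyses the enol ether to the keto aldehyde F5. Intramolecular aldol condensation (piperidinium acetate, benzene, heat) closes ring B at C7=C8 and gives 14.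

2. Step 8. Protonation of the dienolate may show poor facial selectivity, so that the cis isomer returns; deprotonation of the flanked C5–H may be slow; or the enolate may expel the β-silyloxy group. The fallback replaces kinetic protonation by an equilibrium biased by a hydrogen bond, sets out from 14 and comes back at 19. Aqueous HF in MeCN removes the silyl group to give the cis hydroxy enone F6. Hydrogenation (H2, Pd/C, EtOAc) gives the cis-fused hydroxy ketone F7, drawn as the 7α-isopropyl epimer expected from addition to the open β face. Equilibration of C5 and C7 with DBU in toluene at 60 °C should favour the trans-fused 7β-isopropyl hydroxy ketone F8, because there the 4β-hydroxyl can hydrogen-bond to the C6 carbonyl. LiBH(s-Bu)3 in THF at −78 °C then attacks C6 from the α face and gives 19.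

3. Step 3. The ketene may add syn to the silyloxy group (poor facial selectivity), which would set C10 and C5 wrongly relative to C4, or ZnCl2 may ionise the tertiary allylic ether with loss of enantiopurity. The fallback builds ring A onto a preformed cyclobutanone, sets out from 4 and comes back at 7. Dichloroketene from 4 (Zn–Cu couple, Et2O/DME) adds to the terminal alkene of 6-methylhept-6-en-2-one F9 (bought, or made by Sakurai allylation of methyl vinyl ketone with trimethyl(2-methylallyl)silane and TiCl4) to give the racemic dichlorocyclobutanone F10. Zn and NH4Cl in MeOH give the achiral diketone F11. A proline-catalysed desymmetrising intramolecular aldol reaction (DMSO, rt, proline enantiomer that leads to the 1R,5S,6S product) then closes ring A by attack of the cyclobutanone enamine on the methyl ketone. The tether enforces the cis fusion and the hydroxyl should end up trans to the C6 carbonyl arm, as in proline-catalysed enolexo aldol cyclisations, which gives the ketol F12. Silylation (t-BuMe2SiOTf, 2,6-lutidine) gives 7.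

**Further compounds**

F1 | step 6 | 5-[(tert-butyldimethylsilyl)oxy]-1,5-dimethyl-7-[(trimethylsilyl)oxy]bicyclo[4.2.0]oct-7-ene (stereocentres as in 7) | C[Si](C)(C)OC1=C[C@@]2(C)CCC[C@](C)(O[Si](C)(C)C(C)(C)C)[C@H]21
F2 | step 6 | 2-[(tert-butyldimethylsilyl)oxy]-6-formyl-2,6-dimethylcyclohexane-1-carboxylic acid (stereocentres as in 7) | O=C[C@@]1(C)CCC[C@](C)(O[Si](C)(C)C(C)(C)C)[C@H]1C(=O)O
F3 | step 6 | 2-[(tert-butyldimethylsilyl)oxy]-6-(2-methoxyethenyl)-2,6-dimethylcyclohexane-1-carboxylic acid (stereocentres as in 7) | COC=C[C@@]1(C)CCC[C@](C)(O[Si](C)(C)C(C)(C)C)[C@H]1C(=O)O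
F4 | step 6 | 1-{2-[(tert-butyldimethylsilyl)oxy]-6-(2-methoxyethenyl)-2,6-dimethylcyclohexyl}-3-methylbutan-1-one (stereocentres as in 7) | COC=C[C@@]1(C)CCC[C@](C)(O[Si](C)(C)C(C)(C)C)[C@H]1C(=O)CC(C)C
F5 | step 6 | {3-[(tert-butyldimethylsilyl)oxy]-1,3-dimethyl-2-(3-methylbutanoyl)cyclohexyl}acetaldehyde (stereocentres as in 7) | O=CC[C@@]1(C)CCC[C@](C)(O[Si](C)(C)C(C)(C)C)[C@H]1C(=O)CC(C)C
F6 | step 8 | (4aR,8S,8aS)-8-hydroxy-4a,8-dimethyl-2-(propan-2-yl)-4a,5,6,7,8,8a-hexahydronaphthalen-1(4H)-one | CC(C)C1=CC[C@@]2(C)CCC[C@](C)(O)[C@H]2C1=O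
F7 | step 8 | cis-fused 4β-hydroxyeudesman-6-one (5β-H, 7α-isopropyl) | CC(C)[C@H]1CC[C@@]2(C)CCC[C@](C)(O)[C@H]2C1=O
F8 | step 8 | trans-fused 4β-hydroxyeudesman-6-one (5α-H, 7β-isopropyl) | CC(C)[C@@H]1CC[C@@]2(C)CCC[C@](C)(O)[C@@H]2C1=O
F9 | step 3 | 6-methylhept-6-en-2-one | CC(=O)CCCC(C)=C
F10 | step 3 | 2,2-dichloro-3-methyl-3-(4-oxopentyl)cyclobutan-1-one (racemic) | CC(=O)CCCC1(C)CC(=O)C1(Cl)Cl
F11 | step 3 | 3-methyl-3-(4-oxopentyl)cyclobutan-1-one | CC(=O)CCCC1(C)CC(=O)C1
F12 | step 3 | (1R,5S,6S)-5-hydroxy-1,5-dimethylbicyclo[4.2.0]octan-7-one | O=C1C[C@@]2(C)CCC[C@](C)(O)[C@H]21
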